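**Plan**

1. Retrosynthetic cuts: hydroxyquinone ← 2,5-dimethoxyquinone ← tetramethoxyarene; ring C3–CH3 back to a C3 ketone (enol triflate); ring C2–CH3 back to an exocyclic methylene beside that ketone; the bond from the quaternary ring carbon C1 to the first side-chain CH2 by conjugate addition; the diene back to a prenyl arene.
2. Enabling feature: ring C1 lies β to ring C3, the methyl-bearing sp2 carbon that can be carried as C=O, so the cyclohexene is 3-methylcyclohex-2-enone in disguise. The chain CH2 bonded to C1 is the terminus of a vinyl group on the E-trisubstituted alkene, i.e. of a 1,3-diene.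
3. Forward: arene prenylation, E-selective allylic oxidation and methylenation give the aryl diene. Hydrozirconation and copper-catalysed asymmetric conjugate addition join it to 3-methylcyclohexenone; no ring is closed (the ring is the enone ring), and the enolate is kept as its silyl ether.
4. Then α-methylenation, CBS reduction, OH-directed hydrogenation and re-oxidation install the C2 methyl; kinetic enol triflate and methyl coupling give the ring alkene; (NH4)2Ce(NO3)6 oxidation and selective hydrolysis give the quinone.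
5. Stereochemistry: C1 (R) from the chiral copper catalyst; C2 (S) relayed by directed hydrogenation from a carbinol set by the CBS catalyst; E alkene from the SeO2 oxidation of the prenyl group.

Key step: step 4

Remark: the SMILES fixes the ring stereocentres as 1R,2S, i.e. the side chain on C1 is cis to the methyl on C2, and the route is planned for this isomer; Ar below means 2,3,5,6-tetramethoxyphenyl.

Step 1
Reactants: 1 1,2,4,5-tetramethoxybenzene; 2 1-bromo-3-methylbut-2-ene (prenyl bromide)
Product: 4 1,2,4,5-tetramethoxy-3-(3-methylbut-2-en-1-yl)benzene, via aryllithium 3 (not isolated)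
Conditions: n-BuLi, TMEDA, THF, 0 °C; CuBr·SMe2 (10 mol %), then 2, −78 °C to rt
Reagents that add atoms: none
Why: Directed ortho-metalation takes place at one of the two equivalent ring positions flanked by methoxy groups, and copper-catalysed allylation of the aryllithium at the primary carbon of prenyl bromide (SN2, no allylic transposition) should give the linear prenyl arene.

Step 2
Reactants: 4 1,2,4,5-tetramethoxy-3-(3-methylbut-2-en-1-yl)benzene
Product: 6 (2E)-2-methyl-4-Ar-but-2-enal, via allylic alcohol 5 (not isolated)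
Conditions: SeO2 (0.5 equiv), t-BuOOH, CH2Cl2, rt; filtration; MnO2, CH2Cl2, rt
Reagents that add atoms: selenium dioxide, O=[Se]=O (oxygen carrier); tert-butyl hydroperoxide, CC(C)(C)OO (terminal oxidant)
Why: SeO2 allylic oxidation (Riley type: ene reaction, then 2,3-sigmatropic shift) is expected to hydroxylate only the methyl group trans to the benzylic chain on the more substituted alkene carbon, which fixes the E geometry of the side-chain alkene for the rest of the route, and MnO2 then takes the allylic alcohol 5 (any aldehyde already formed converging) to enal 6.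

Step 3
Reactants: 6 (2E)-2-methyl-4-Ar-but-2-enal
Product: 7 1,2,4,5-tetramethoxy-3-[(2E)-3-methylpenta-2,4-dien-1-yl]benzene
Conditions: Ph3PCH3Br, KOtBu, THF, 0 °C to rt
Reagents that add atoms: methyltriphenylphosphonium bromide, C[P+](c1ccccc1)(c1ccccc1)c1ccccc1.[Br-]
Why: Wittig methylenation of the aldehyde with the non-stabilised ylide should give the terminal 1,3-diene and leave the E-trisubstituted alkene unchanged.

Step 4
Reactants: 7 1,2,4,5-tetramethoxy-3-[(2E)-3-methylpenta-2,4-dien-1-yl]benzene; 8 3-methylcyclohex-2-en-1-one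
Product: 10 trimethyl({(3R)-3-methyl-3-[(3E)-3-methyl-5-Ar-pent-3-en-1-yl]cyclohex-1-en-1-yl}oxy)silane, via alkylzirconocene chloride 9 (not isolated)
Conditions: Cp2Zr(H)Cl, CH2Cl2, rt; then CuCl (10 mol %), AgNTf2 (11 mol %), BINOL-derived bis(1-phenylethyl)amine phosphoramidite (10 mol %), 8, Me3SiCl, Et2O, rt; non-aqueous work-up
Reagents that add atoms: chlorotrimethylsilane, C[Si](C)(C)Cl
Why: Cp2Zr(H)Cl adds syn and 1,2 to the monosubstituted vinyl group of diene 7 with zirconium at the terminal carbon, giving the primary homoallylic alkylzirconocene 9; transmetalation to the chiral copper–phosphoramidite complex, π-complexation and oxidative addition at the β-carbon of enone 8 and reductive elimination then form the bond between the chain terminus and the ring carbon, and Me3SiCl traps the enolate as the regiodefined silyl enol ether 10. The closest known reaction type is the copper-catalysed asymmetric conjugate addition of alkylzirconocenes, made by hydrozirconation of terminal alkenes, to 3-methylcyclohex-2-enone, which builds all-carbon quaternary centres. No ring is closed, since the six-membered ring of the target is the enone ring itself. The new quaternary stereocentre is under catalyst control: the enantiomer of the phosphoramidite ligand is chosen so that the alkyl group adds to the enone face that leads to the R configuration. The step needs 1,4- instead of 1,2-addition, which the soft organocopper intermediate and Me3SiCl secure, and hydrozirconation of the terminal instead of the internal alkene, which the steric demand of Cp2Zr(H)Cl towards the trisubstituted alkene secures. In effect two acceptor-type carbons, an alkene terminus and an enone β-carbon, are joined after polarity reversal of the diene terminus by hydrometalation.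

Step 5
Reactants: 10 trimethyl({(3R)-3-methyl-3-[(3E)-3-methyl-5-Ar-pent-3-en-1-yl]cyclohex-1-en-1-yl}oxy)silane
Product: 13 (3R)-3-methyl-2-methylidene-3-[(3E)-3-methyl-5-Ar-pent-3-en-1-yl]cyclohexan-1-one, via Mannich base 11 (not isolated), via methiodide 12 (not isolated)
Conditions: Me2N=CH2 I (Eschenmoser's salt), CH2Cl2, rt; MeI; then DBU, CH2Cl2, rt
Reagents that add atoms: N,N-dimethylmethyleneiminium iodide, C=[N+](C)C.[I-]
Why: The Mannich reaction of the silyl enol ether with the preformed iminium salt can only take place at the enol ether carbon next to the quaternary centre, so the regiochemistry set in step 4 is carried over, and N-methylation followed by base-induced E1cB loss of trimethylamine should give the exocyclic enone, in which the transient stereocentre of 11 and 12 is erased.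

Step 6
Reactants: 13 (3R)-3-methyl-2-methylidene-3-[(3E)-3-methyl-5-Ar-pent-3-en-1-yl]cyclohexan-1-one
Product: 14 (1S,3R)-3-methyl-2-methylidene-3-[(3E)-3-methyl-5-Ar-pent-3-en-1-yl]cyclohexan-1-ol
Conditions: (R)-2-methyl-CBS-oxazaborolidine (20 mol %), catecholborane, toluene, −78 °C; aqueous work-up
Reagents that add atoms: none
Why: Corey–Bakshi–Shibata reduction: the oxazaborolidine–borane complex binds the ketone with the α-methylene side (backed by the quaternary carbon) as the large group and the ring CH2 as the small group and delivers hydride 1,2 to one carbonyl face, so the new carbinol centre (expected 1S with the R catalyst) is set by the catalyst and not by the small methyl/chain difference at the quaternary carbon.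

Step 7
Reactants: 14 (1S,3R)-3-methyl-2-methylidene-3-[(3E)-3-methyl-5-Ar-pent-3-en-1-yl]cyclohexan-1-ol
Product: 15 (1S,2S,3R)-2,3-dimethyl-3-[(3E)-3-methyl-5-Ar-pent-3-en-1-yl]cyclohexan-1-ol
Conditions: [Rh(nbd)(dppb)]BF4 (5 mol %), H2 (50 atm), CH2Cl2, rt
Reagents that add atoms: none
Why: Hydroxyl-directed hydrogenation: the cationic rhodium–diphosphine catalyst binds the pseudo-axial hydroxyl and delivers both hydrogens to the exocyclic 1,1-disubstituted alkene from the hydroxyl face, so that H at C2 ends cis to OH and the new methyl group trans to OH and cis to the side chain (2S), while the unactivated trisubstituted side-chain alkene should be reduced far more slowly by this catalyst.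

Step 8
Reactants: 15 (1S,2S,3R)-2,3-dimethyl-3-[(3E)-3-methyl-5-Ar-pent-3-en-1-yl]cyclohexan-1-ol
Product: 16 (2S,3R)-2,3-dimethyl-3-[(3E)-3-methyl-5-Ar-pent-3-en-1-yl]cyclohexan-1-one
Conditions: Pr4N[RuO4] (5 mol %), N-methylmorpholine N-oxide, 4 Å molecular sieves, CH2Cl2, rt
Reagents that add atoms: none
Why: Ley–Griffith oxidation with catalytic perruthenate and N-methylmorpholine N-oxide returns the ketone under neutral conditions, which should leave the α-methyl stereocentre untouched.

Step 9
Reactants: 16 (2S,3R)-2,3-dimethyl-3-[(3E)-3-methyl-5-Ar-pent-3-en-1-yl]cyclohexan-1-one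
Product: 18 (5R,6S)-5,6-dimethyl-5-[(3E)-3-methyl-5-Ar-pent-3-en-1-yl]cyclohex-1-en-1-yl trifluoromethanesulfonate, via potassium enolate 17 (not isolated)
Conditions: KN(SiMe3)2, THF, −78 °C; PhNTf2, −78 °C to 0 °C
Reagents that add atoms: N-phenylbis(trifluoromethanesulfonimide), O=S(=O)(N(c1ccccc1)S(=O)(=O)C(F)(F)F)C(F)(F)F
Why: Kinetic deprotonation by the hindered amide at −78 °C should occur at the ring CH2 α to the carbonyl and not at the α-methine flanked by the quaternary carbon, so that the enolate and its triflate (O-sulfonylation with PhNTf2) form away from the C2 stereocentre, which is kept.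

Step 10
Reactants: 18 (5R,6S)-5,6-dimethyl-5-[(3E)-3-methyl-5-Ar-pent-3-en-1-yl]cyclohex-1-en-1-yl trifluoromethanesulfonate
Product: 19 1,2,4,5-tetramethoxy-3-{(2E)-3-methyl-5-[(1R,2S)-1,2,3-trimethylcyclohex-3-en-1-yl]pent-2-en-1-yl}benzene
Conditions: MeMgBr, Fe(acac)3 (5 mol %), THF/NMP, −30 °C
Reagents that add atoms: methylmagnesium bromide, C[Mg]Br
Why: Iron-catalysed Kumada-type cross-coupling of the alkenyl triflate with the methyl Grignard reagent should replace the triflate by methyl with the double bond kept in place, giving the trisubstituted ring alkene without touching either stereocentre.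

Step 11
Reactants: 19 1,2,4,5-tetramethoxy-3-{(2E)-3-methyl-5-[(1R,2S)-1,2,3-trimethylcyclohex-3-en-1-yl]pent-2-en-1-yl}benzene
Product: 20 2,5-dimethoxy-3-{(2E)-3-methyl-5-[(1R,2S)-1,2,3-trimethylcyclohex-3-en-1-yl]pent-2-en-1-yl}cyclohexa-2,5-diene-1,4-dione
Conditions: (NH4)2Ce(NO3)6, MeCN/H2O, 0 °C
Reagents that add atoms: water, O
Why: Oxidative demethylation of a para-dimethoxy pair by the cerium reagent (two one-electron oxidations, attack of water, loss of two molecules of methanol) should give the 2,5-dimethoxy-1,4-benzoquinone as the main product, the two possible para-quinones being identical by the symmetry of the arene, with the isolated alkenes left intact.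

Step 12
Reactants: 20 2,5-dimethoxy-3-{(2E)-3-methyl-5-[(1R,2S)-1,2,3-trimethylcyclohex-3-en-1-yl]pent-2-en-1-yl}cyclohexa-2,5-diene-1,4-dione
Product: 21 Metachromin C
Conditions: HClO4 (70 % aq), THF, 0 °C to rt
Reagents that add atoms: water, O
Why: Acid-catalysed vinylogous ester hydrolysis (addition of water, elimination of methanol) is expected at the methoxy-bearing carbon next to the side chain, because that methoxy group is forced out of the quinone plane by its two neighbours, donates less and leaves the more electrophilic carbon, a selectivity known for 3-alkyl-2,5-dimethoxy-1,4-benzoquinones, and this gives the hydroxyquinone with OH next to the chain and the remote methoxy group kept.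

**Compound list**

1 | 1,2,4,5-tetramethoxybenzene | COc1cc(OC)c(OC)cc1OC | starting material
2 | 1-bromo-3-methylbut-2-ene (prenyl bromide) | CC(C)=CCBr | starting material
3 | (2,3,5,6-tetramethoxyphenyl)lithium | COc1cc(OC)c(OC)c([Li])c1OC | intermediate
4 | 1,2,4,5-tetramethoxy-3-(3-methylbut-2-en-1-yl)benzene | COc1cc(OC)c(OC)c(CC=C(C)C)c1OC | intermediate
5 | (2E)-2-methyl-4-(2,3,5,6-tetramethoxyphenyl)but-2-en-1-ol | COc1cc(OC)c(OC)c(C/C=C(\C)CO)c1OC | intermediate
6 | (2E)-2-methyl-4-(2,3,5,6-tetramethoxyphenyl)but-2-enal | COc1cc(OC)c(OC)c(C/C=C(\C)C=O)c1OC | intermediate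
7 | 1,2,4,5-tetramethoxy-3-[(2E)-3-methylpenta-2,4-dien-1-yl]benzene | COc1cc(OC)c(OC)c(C/C=C(\C)C=C)c1OC | intermediate
8 | 3-methylcyclohex-2-en-1-one | CC1=CC(=O)CCC1 | starting material
9 | chlorobis(cyclopentadienyl)[(3E)-3-methyl-5-(2,3,5,6-tetramethoxyphenyl)pent-3-en-1-yl]zirconium | COc1cc(OC)c(OC)c(C/C=C(\C)CC[Zr](Cl)(C2C=CC=C2)C2C=CC=C2)c1OC | intermediate
10 | trimethyl({(3R)-3-methyl-3-[(3E)-3-methyl-5-(2,3,5,6-tetramethoxyphenyl)pent-3-en-1-yl]cyclohex-1-en-1-yl}oxy)silane | COc1cc(OC)c(OC)c(C/C=C(\C)CC[C@@]2(C)CCCC(O[Si](C)(C)C)=C2)c1OC | intermediate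
11 | (3R)-2-[(dimethylamino)methyl]-3-methyl-3-[(3E)-3-methyl-5-(2,3,5,6-tetramethoxyphenyl)pent-3-en-1-yl]cyclohexan-1-one (both C2 epimers) | COc1cc(OC)c(OC)c(C/C=C(\C)CC[C@@]2(C)CCCC(=O)C2CN(C)C)c1OC | intermediate
12 | trimethyl({(2R)-2-methyl-2-[(3E)-3-methyl-5-(2,3,5,6-tetramethoxyphenyl)pent-3-en-1-yl]-6-oxocyclohexyl}methyl)ammonium iodide (both epimers at the ring CH) | COc1cc(OC)c(OC)c(C/C=C(\C)CC[C@@]2(C)CCCC(=O)C2C[N+](C)(C)C)c1OC.[I-] | intermediate
13 | (3R)-3-methyl-2-methylidene-3-[(3E)-3-methyl-5-(2,3,5,6-tetramethoxyphenyl)pent-3-en-1-yl]cyclohexan-1-one | COc1cc(OC)c(OC)c(C/C=C(\C)CC[C@@]2(C)CCCC(=O)C2=C)c1OC | intermediate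
14 | (1S,3R)-3-methyl-2-methylidene-3-[(3E)-3-methyl-5-(2,3,5,6-tetramethoxyphenyl)pent-3-en-1-yl]cyclohexan-1-ol | COc1cc(OC)c(OC)c(C/C=C(\C)CC[C@@]2(C)CCC[C@H](O)C2=C)c1OC | intermediate
15 | (1S,2S,3R)-2,3-dimethyl-3-[(3E)-3-methyl-5-(2,3,5,6-tetramethoxyphenyl)pent-3-en-1-yl]cyclohexan-1-ol | COc1cc(OC)c(OC)c(C/C=C(\C)CC[C@@]2(C)CCC[C@H](O)[C@H]2C)c1OC | intermediate
16 | (2S,3R)-2,3-dimethyl-3-[(3E)-3-methyl-5-(2,3,5,6-tetramethoxyphenyl)pent-3-en-1-yl]cyclohexan-1-one | COc1cc(OC)c(OC)c(C/C=C(\C)CC[C@@]2(C)CCCC(=O)[C@H]2C)c1OC | intermediate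
17 | potassium (5R,6S)-5,6-dimethyl-5-[(3E)-3-methyl-5-(2,3,5,6-tetramethoxyphenyl)pent-3-en-1-yl]cyclohex-1-en-1-olate | COc1cc(OC)c(OC)c(C/C=C(\C)CC[C@@]2(C)CCC=C([O-])[C@H]2C)c1OC.[K+] | intermediate
18 | (5R,6S)-5,6-dimethyl-5-[(3E)-3-methyl-5-(2,3,5,6-tetramethoxyphenyl)pent-3-en-1-yl]cyclohex-1-en-1-yl trifluoromethanesulfonate | COc1cc(OC)c(OC)c(C/C=C(\C)CC[C@@]2(C)CCC=C(OS(=O)(=O)C(F)(F)F)[C@H]2C)c1OC | intermediate
19 | 1,2,4,5-tetramethoxy-3-{(2E)-3-methyl-5-[(1R,2S)-1,2,3-trimethylcyclohex-3-en-1-yl]pent-2-en-1-yl}benzene | COc1cc(OC)c(OC)c(C/C=C(\C)CC[C@@]2(C)CCC=C(C)[C@H]2C)c1OC | intermediate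
20 | 2,5-dimethoxy-3-{(2E)-3-methyl-5-[(1R,2S)-1,2,3-trimethylcyclohex-3-en-1-yl]pent-2-en-1-yl}cyclohexa-2,5-diene-1,4-dione | COC1=CC(=O)C(OC)=C(C/C=C(\C)CC[C@@]2(C)CCC=C(C)[C@H]2C)C1=O | intermediate
21 | Metachromin C, 2-hydroxy-5-methoxy-3-{(2E)-3-methyl-5-[(1R,2S)-1,2,3-trimethylcyclohex-3-en-1-yl]pent-2-en-1-yl}cyclohexa-2,5-diene-1,4-dione | COC1=CC(=O)C(O)=C(C/C=C(\C)CC[C@@]2(C)CCC=C(C)[C@H]2C)C1=O | target

**Totals and risks**

Total step count: 12. Longest linear sequence: 12 steps (1 to 21; 2 and 8 enter as purchased reagents).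

Steps most likely to fail:

Step 4. The hydrozirconation may be incomplete or touch the internal alkene, the electron-rich arene may slow the transfer from zirconium to copper, the silyl trapping of the enolate may be incomplete, and the enantioselectivity may fall short. Fallback from 7, returning at 10: hydroboration of the terminal alkene of 7 with 9-BBN gives the B-alkyl-9-borabicyclo[3.3.1]nonane F1, which NaOH/H2O2 oxidises to (3E)-3-methyl-5-Ar-pent-3-en-1-ol F2; CBr4/PPh3 gives 3-[(2E)-5-bromo-3-methylpent-2-en-1-yl]-1,2,4,5-tetramethoxybenzene F3; magnesium in Et2O gives the Grignard reagent F4; its conjugate addition to 8 with Cu(OTf)2 and a chiral N-heterocyclic carbene ligand (from an imidazolinium salt) gives the bromomagnesium enolate F5, which Me3SiCl/Et3N converts into 10.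

Step 7. The hydrogenation may lose facial control, because the directing hydroxyl has to sit syn-axial to the methyl group on the quaternary carbon; the allylic alcohol may isomerise to the ketone with loss of the C2 configuration; or the side-chain alkene may be partly reduced. Fallback from 13, returning at 16: direct hydrogenation of the C=C bond of the α-methylene ketone with Ru(OAc)2(BINAP), using the BINAP enantiomer that gives the 2S centre; the carbonyl-chelated enone is reduced under catalyst control and unfunctionalised alkenes are left alone. Steps 6 to 8 are then not needed and no new compound is made (F0).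

Step 12. Water may attack the other methoxy-bearing carbon, both methoxy groups may be hydrolysed, or the acid may cyclise the hydroxyquinone onto the side-chain alkene. Fallback from 20, returning at 21: KOH in MeOH/H2O hydrolyses both vinylogous esters to 2,5-dihydroxy-3-{(2E)-3-methyl-5-[(1R,2S)-1,2,3-trimethylcyclohex-3-en-1-yl]pent-2-en-1-yl}cyclohexa-2,5-diene-1,4-dione F6, and one equivalent of Me2SO4 with K2CO3 in acetone should methylate the less hindered oxygen, the one remote from the side chain.

**Further compounds**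

F1 | step 4 | 9-[(3E)-3-methyl-5-(2,3,5,6-tetramethoxyphenyl)pent-3-en-1-yl]-9-borabicyclo[3.3.1]nonane | COc1cc(OC)c(OC)c(C/C=C(\C)CCB2C3CCCC2CCC3)c1OC
F2 | step 4 | (3E)-3-methyl-5-(2,3,5,6-tetramethoxyphenyl)pent-3-en-1-ol | COc1cc(OC)c(OC)c(C/C=C(\C)CCO)c1OC
F3 | step 4 | 3-[(2E)-5-bromo-3-methylpent-2-en-1-yl]-1,2,4,5-tetramethoxybenzene | COc1cc(OC)c(OC)c(C/C=C(\C)CCBr)c1OC
F4 | step 4 | bromo[(3E)-3-methyl-5-(2,3,5,6-tetramethoxyphenyl)pent-3-en-1-yl]magnesium | COc1cc(OC)c(OC)c(C/C=C(\C)CC[Mg]Br)c1OC
F5 | step 4 | bromomagnesium (3R)-3-methyl-3-[(3E)-3-methyl-5-(2,3,5,6-tetramethoxyphenyl)pent-3-en-1-yl]cyclohex-1-en-1-olate | COc1cc(OC)c(OC)c(C/C=C(\C)CC[C@@]2(C)CCCC(O[Mg]Br)=C2)c1OC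
F0 | step 7 | none | none
F6 | step 12 | 2,5-dihydroxy-3-{(2E)-3-methyl-5-[(1R,2S)-1,2,3-trimethylcyclohex-3-en-1-yl]pent-2-en-1-yl}cyclohexa-2,5-diene-1,4-dione | OC1=CC(=O)C(O)=C(C/C=C(\C)CC[C@@]2(C)CCC=C(C)[C@H]2C)C1=O
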